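**Retrosynthetic overview**

1. Gnetin K is cut at the aryl–alkyl bond between C6 of dihydrobenzofuran A (the ring system carrying the guaiacyl group) and C3 of dihydrobenzofuran B (the one carrying the stilbene). An aryl bromide (A) and a C3 carboxylic acid as its N-acyloxyphthalimide (B) are joined by nickel-electrocatalytic decarboxylative arylation.
2. Enabling feature: C3 of ring system B is a benzylic carbon inside the five-membered O1–C2–C3–C3a–C7a ring. Its radical is planar, cannot open the ring (the C2–O1 bond is orthogonal to the radical p orbital) and is shielded on one face by the C2 aryl group, so any C3-epimer mixture converges on the trans ring. C6 of ring system A is the unhindered carbon meta to both ring oxygens.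
3. Each dihydrobenzofuran is made the same way: 5-bromo-2-iodoresorcinol → bis(4-silyloxybenzyl) ether → iodine–magnesium exchange/oxalate → aryldiazoacetate → enantioselective dirhodium-carbene 1,5 C–H insertion. One benzyl ether becomes C2 with its aryl group; its twin stays as a fluoride-labile phenol protecting group.
4. Order of ring formation: furan ring of A (step 6), then C3 arylation of A by iron-catalysed decarboxylative coupling (step 10); furan ring of B (step 15), then Heck stilbene (step 16); union (step 19); one fluoride-triggered unmasking of all seven phenols (step 20).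

Key step: step 19

Abbreviations: TBS = tert-butyldimethylsilyl; TBSO = tert-butyldimethylsilyloxy; PTTL = N-phthaloyl-tert-leucinate; DIAD = diisopropyl azodicarboxylate; DIC = N,N'-diisopropylcarbodiimide; dppBz = 1,2-bis(diphenylphosphino)benzene; TBAF = tetrabutylammonium fluoride.

Remark (catalyst sense): Rh2(S-PTTL)4 is assumed to give the (2R)-configured cis-dihydrobenzofuran (step 15) and Rh2(R-PTTL)4 its mirror image (step 6), by analogy with mono-ortho-benzyloxy aryldiazoacetates. If the sense is opposite, the two catalysts are exchanged.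

Remark (C3 epimers): esters, acids and N-acyloxyphthalimides are drawn as the cis isomers from the insertion. Partial epimerisation at C3 on the way is harmless, because C3 becomes a planar radical in steps 10 and 19.

Remark: tert-butyldimethyl(4-vinylphenoxy)silane is taken as a purchased material.

**Route**

Step 1
Reactants: 1 5-bromoresorcinol (5-bromobenzene-1,3-diol)
Product: 2 5-bromo-2-iodobenzene-1,3-diol
Conditions: iodine, NaHCO3, H2O/THF, 0 °C to rt
Reagents that add atoms: iodine, [I][I]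
Why: Electrophilic iodination of the resorcinol monoanion should take place at C2 between the two hydroxyl groups, as with resorcinol itself, the other activated positions being flanked by bromine as well.

Step 2
Reactants: 3 vanillin (4-hydroxy-3-methoxybenzaldehyde)
Product: 5 [4-(TBSO)-3-methoxyphenyl]methanol, via silylated vanillin 4 (not isolated)
Conditions: TBSCl, imidazole, CH2Cl2, rt; then MeOH, NaBH4, 0 °C
Reagents that add atoms: tert-butyldimethylsilyl chloride, CC(C)(C)[Si](C)(C)Cl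
Why: Imidazole-mediated silylation of the phenol is followed in the same flask by chemoselective borohydride reduction of the aldehyde.

Step 3
Reactants: 2 5-bromo-2-iodobenzene-1,3-diol; 5 [4-(TBSO)-3-methoxyphenyl]methanol (2.2 equiv)
Product: 6 5-bromo-2-iodo-1,3-bis{[4-(TBSO)-3-methoxybenzyl]oxy}benzene
Conditions: PPh3, DIAD, THF, 0 °C to rt
Reagents that add atoms: none
Why: Mitsunobu etherification of both acidic phenols with the primary benzylic alcohol runs under neutral conditions that leave aryl silyl ethers intact.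

Step 4
Reactants: 6 5-bromo-2-iodo-1,3-bis{[4-(TBSO)-3-methoxybenzyl]oxy}benzene
Product: 8 methyl 2-(4-bromo-2,6-bis{[4-(TBSO)-3-methoxybenzyl]oxy}phenyl)-2-oxoacetate, via arylmagnesium chloride 7 (not isolated)
Conditions: iPrMgCl·LiCl, THF, −40 °C; then cannulated into dimethyl oxalate (3 equiv), THF, −78 to −20 °C; aq. NH4Cl
Reagents that add atoms: dimethyl oxalate, COC(=O)C(=O)OC
Why: Iodine–magnesium exchange (turbo-Grignard) is selective for the carbon–iodine bond flanked by two alkoxy groups over the aryl bromide, and inverse addition to excess oxalate stops at the aryl glyoxylate.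

Step 5
Reactants: 8 methyl 2-(4-bromo-2,6-bis{[4-(TBSO)-3-methoxybenzyl]oxy}phenyl)-2-oxoacetate
Product: 10 methyl 2-(4-bromo-2,6-bis{[4-(TBSO)-3-methoxybenzyl]oxy}phenyl)-2-diazoacetate, via tosylhydrazone 9 (not isolated)
Conditions: TsNHNH2, THF, 50 °C; then Et3N, CH2Cl2, rt
Reagents that add atoms: 4-methylbenzenesulfonohydrazide, Cc1ccc(cc1)S(=O)(=O)NN
Why: Condensation at the activated ketone of the α-keto ester followed by base-induced loss of sulfinate (Bamford–Stevens reaction) gives the aryldiazoacetate.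

Step 6
Reactants: 10 methyl 2-(4-bromo-2,6-bis{[4-(TBSO)-3-methoxybenzyl]oxy}phenyl)-2-diazoacetate
Product: 11 methyl (2S,3R)-6-bromo-2-[4-(TBSO)-3-methoxyphenyl]-4-{[4-(TBSO)-3-methoxybenzyl]oxy}-2,3-dihydrobenzofuran-3-carboxylate
Conditions: Rh2(R-PTTL)4 (1 mol%), toluene, −60 °C
Reagents that add atoms: none
Why: Enantioselective intramolecular 1,5 C–H insertion of the donor/acceptor dirhodium carbene into the ether-activated benzylic C–H bond closes the five-membered ring; the chiral carboxylate ligands select one enantiotopic benzylic hydrogen and should give the cis (2S,3R) ester, and the two ortho ethers are homotopic so no regiochemical issue arises.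

Step 7
Reactants: 11 methyl (2S,3R)-6-bromo-2-[4-(TBSO)-3-methoxyphenyl]-4-{[4-(TBSO)-3-methoxybenzyl]oxy}-2,3-dihydrobenzofuran-3-carboxylate
Product: 12 (2S,3R)-6-bromo-2-[4-(TBSO)-3-methoxyphenyl]-4-{[4-(TBSO)-3-methoxybenzyl]oxy}-2,3-dihydrobenzofuran-3-carboxylic acid
Conditions: Me3SnOH, 1,2-dichloroethane, 70 °C; then 0.1 M aq. HCl wash
Reagents that add atoms: trimethyltin hydroxide, C[Sn](C)(C)O
Why: Trimethyltin hydroxide cleaves the methyl ester by essentially neutral acyl substitution, which should spare the aryl silyl ethers and the aryl bromide and leave C2 untouched.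

Step 8
Reactants: 12 (2S,3R)-6-bromo-2-[4-(TBSO)-3-methoxyphenyl]-4-{[4-(TBSO)-3-methoxybenzyl]oxy}-2,3-dihydrobenzofuran-3-carboxylic acid
Product: 13 1,3-dioxoisoindolin-2-yl (2S,3R)-6-bromo-2-[4-(TBSO)-3-methoxyphenyl]-4-{[4-(TBSO)-3-methoxybenzyl]oxy}-2,3-dihydrobenzofuran-3-carboxylate
Conditions: N-hydroxyphthalimide, DIC, DMAP (cat.), CH2Cl2, rt
Reagents that add atoms: N-hydroxyphthalimide, O=C1c2ccccc2C(=O)N1O
Why: Carbodiimide esterification gives the redox-active ester needed for single-electron decarboxylation.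

Step 9
Reactants: 1 5-bromoresorcinol
Product: 14 1-bromo-3,5-bis(TBSO)benzene
Conditions: TBSCl, imidazole, DMF, rt
Reagents that add atoms: tert-butyldimethylsilyl chloride, CC(C)(C)[Si](C)(C)Cl
Why: Standard silylation of both phenols.

Step 10
Reactants: 13 1,3-dioxoisoindolin-2-yl (2S,3R)-6-bromo-2-[4-(TBSO)-3-methoxyphenyl]-4-{[4-(TBSO)-3-methoxybenzyl]oxy}-2,3-dihydrobenzofuran-3-carboxylate; 14 1-bromo-3,5-bis(TBSO)benzene (2.6 equiv)
Product: 16 (2S,3S)-6-bromo-3-[3,5-bis(TBSO)phenyl]-2-[4-(TBSO)-3-methoxyphenyl]-4-{[4-(TBSO)-3-methoxybenzyl]oxy}-2,3-dihydrobenzofuran, via diarylzinc 15 (not isolated)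
Conditions: 14, n-BuLi, THF, −78 °C; ZnCl2 (1.3 equiv), to rt; then 13, Fe(acac)3 (20 mol%), dppBz (24 mol%), THF/toluene, rt
Reagents that add atoms: none
Why: Iron-catalysed decarboxylative arylation of a redox-active ester with a diarylzinc (Negishi-type radical cross-coupling): electron transfer releases CO2 and a planar benzylic C3 radical that recombines with the aryliron species on the face opposite the C2 aryl group, so either C3 epimer should give the trans (2S,3S) product, and the iron catalyst does not activate the aryl carbon–bromine bond.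

Step 11
Reactants: 17 4-hydroxybenzaldehyde
Product: 19 [4-(TBSO)phenyl]methanol, via silylated aldehyde 18 (not isolated)
Conditions: TBSCl, imidazole, CH2Cl2, rt; then MeOH, NaBH4, 0 °C
Reagents that add atoms: tert-butyldimethylsilyl chloride, CC(C)(C)[Si](C)(C)Cl
Why: Phenol silylation and chemoselective borohydride reduction of the aldehyde, as in step 2.

Step 12
Reactants: 2 5-bromo-2-iodobenzene-1,3-diol; 19 [4-(TBSO)phenyl]methanol (2.2 equiv)
Product: 20 5-bromo-2-iodo-1,3-bis{[4-(TBSO)benzyl]oxy}benzene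
Conditions: PPh3, DIAD, THF, 0 °C to rt
Reagents that add atoms: none
Why: Double Mitsunobu etherification, as in step 3.

Step 13
Reactants: 20 5-bromo-2-iodo-1,3-bis{[4-(TBSO)benzyl]oxy}benzene
Product: 22 methyl 2-(4-bromo-2,6-bis{[4-(TBSO)benzyl]oxy}phenyl)-2-oxoacetate, via arylmagnesium chloride 21 (not isolated)
Conditions: iPrMgCl·LiCl, THF, −40 °C; then cannulated into dimethyl oxalate (3 equiv), THF, −78 to −20 °C; aq. NH4Cl
Reagents that add atoms: dimethyl oxalate, COC(=O)C(=O)OC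
Why: Selective iodine–magnesium exchange and mono-acylation by oxalate, as in step 4.

Step 14
Reactants: 22 methyl 2-(4-bromo-2,6-bis{[4-(TBSO)benzyl]oxy}phenyl)-2-oxoacetate
Product: 24 methyl 2-(4-bromo-2,6-bis{[4-(TBSO)benzyl]oxy}phenyl)-2-diazoacetate, via tosylhydrazone 23 (not isolated)
Conditions: TsNHNH2, THF, 50 °C; then Et3N, CH2Cl2, rt
Reagents that add atoms: 4-methylbenzenesulfonohydrazide, Cc1ccc(cc1)S(=O)(=O)NN
Why: Tosylhydrazone formation and Bamford–Stevens elimination, as in step 5.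

Step 15
Reactants: 24 methyl 2-(4-bromo-2,6-bis{[4-(TBSO)benzyl]oxy}phenyl)-2-diazoacetate
Product: 25 methyl (2R,3S)-6-bromo-2-[4-(TBSO)phenyl]-4-{[4-(TBSO)benzyl]oxy}-2,3-dihydrobenzofuran-3-carboxylate
Conditions: Rh2(S-PTTL)4 (1 mol%), toluene, −60 °C
Reagents that add atoms: none
Why: The same enantioselective 1,5 C–H insertion as in step 6 with the mirror-image catalyst closes the five-membered ring and should set C2 as R in the cis (2R,3S) ester.

Step 16
Reactants: 25 methyl (2R,3S)-6-bromo-2-[4-(TBSO)phenyl]-4-{[4-(TBSO)benzyl]oxy}-2,3-dihydrobenzofuran-3-carboxylate; 26 tert-butyldimethyl(4-vinylphenoxy)silane (1.5 equiv)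
Product: 27 methyl (2R,3S)-2-[4-(TBSO)phenyl]-4-{[4-(TBSO)benzyl]oxy}-6-[(E)-4-(TBSO)styryl]-2,3-dihydrobenzofuran-3-carboxylate
Conditions: Pd(OAc)2 (5 mol%), P(tBu)3·HBF4 (10 mol%), Cy2NMe, 1,4-dioxane, 80 °C
Reagents that add atoms: none
Why: Mizoroki–Heck reaction at the unhindered aryl bromide; syn insertion and syn β-hydride elimination should give the E-stilbene, and any base-induced epimerisation at C3 is harmless.

Step 17
Reactants: 27 methyl (2R,3S)-2-[4-(TBSO)phenyl]-4-{[4-(TBSO)benzyl]oxy}-6-[(E)-4-(TBSO)styryl]-2,3-dihydrobenzofuran-3-carboxylate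
Product: 28 (2R,3S)-2-[4-(TBSO)phenyl]-4-{[4-(TBSO)benzyl]oxy}-6-[(E)-4-(TBSO)styryl]-2,3-dihydrobenzofuran-3-carboxylic acid
Conditions: Me3SnOH, 1,2-dichloroethane, 70 °C; then 0.1 M aq. HCl wash
Reagents that add atoms: trimethyltin hydroxide, C[Sn](C)(C)O
Why: Neutral tin-hydroxide ester cleavage, as in step 7, should spare the silyl ethers and the stilbene.

Step 18
Reactants: 28 (2R,3S)-2-[4-(TBSO)phenyl]-4-{[4-(TBSO)benzyl]oxy}-6-[(E)-4-(TBSO)styryl]-2,3-dihydrobenzofuran-3-carboxylic acid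
Product: 29 1,3-dioxoisoindolin-2-yl (2R,3S)-2-[4-(TBSO)phenyl]-4-{[4-(TBSO)benzyl]oxy}-6-[(E)-4-(TBSO)styryl]-2,3-dihydrobenzofuran-3-carboxylate
Conditions: N-hydroxyphthalimide, DIC, DMAP (cat.), CH2Cl2, rt
Reagents that add atoms: N-hydroxyphthalimide, O=C1c2ccccc2C(=O)N1O
Why: Carbodiimide esterification to the redox-active ester, as in step 8.

Step 19
Reactants: 29 1,3-dioxoisoindolin-2-yl (2R,3S)-2-[4-(TBSO)phenyl]-4-{[4-(TBSO)benzyl]oxy}-6-[(E)-4-(TBSO)styryl]-2,3-dihydrobenzofuran-3-carboxylate (1.5 equiv, C3-epimer mixture as obtained); 16 (2S,3S)-6-bromo-3-[3,5-bis(TBSO)phenyl]-2-[4-(TBSO)-3-methoxyphenyl]-4-{[4-(TBSO)-3-methoxybenzyl]oxy}-2,3-dihydrobenzofuran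
Product: 30 (2S,3S)-3-[3,5-bis(TBSO)phenyl]-2-[4-(TBSO)-3-methoxyphenyl]-4-{[4-(TBSO)-3-methoxybenzyl]oxy}-6-{(2R,3R)-2-[4-(TBSO)phenyl]-4-{[4-(TBSO)benzyl]oxy}-6-[(E)-4-(TBSO)styryl]-2,3-dihydrobenzofuran-3-yl}-2,3-dihydrobenzofuran
Conditions: NiCl2·6H2O (20 mol%), 2,2'-bipyridine (24 mol%), AgNO3 (0.3 equiv), NMP, Mg anode, reticulated vitreous carbon cathode, undivided cell, constant current, rt
Reagents that add atoms: none
Why: Cathodic reduction keeps nickel low-valent: the zerovalent (or monovalent) bipyridine complex inserts into the only carbon–halogen bond present, the C6–Br bond of 16, while single-electron reduction of the redox-active ester 29 (at the silver-nanoparticle-coated cathode or by low-valent nickel) expels CO2 and phthalimide anion to give the planar benzylic radical at C3 of ring system B; capture of this radical by the arylnickel species gives a trivalent aryl(alkyl)nickel that reductively eliminates to forge the C3–C6 bond between the two halves. The closest known reaction type is the nickel-electrocatalytic decarboxylative arylation of secondary redox-active esters with aryl bromides (silver-modified cathode, sacrificial magnesium anode), the cross-electrophile relative of stereoconvergent nickel arylations of secondary benzylic radicals. No ring is closed. The one new stereocentre, C3 of ring system B, is set by substrate control: the radical is flat, so both C3 epimers of 29 give the same intermediate, and nickel (hence the aryl group) should bond on the face opposite the C2 4-silyloxyphenyl group, reductive elimination then proceeding with retention to the trans (2R,3R) ring, while C2 and the two centres of 16 are untouched. The step needs chemoselective C–Br activation and radical capture faster than β-hydride loss or ring opening: the stilbene and aryl silyl ethers lie outside the potential window, opening of the C3 radical would be the reverse of a 5-endo closure (the C2–O1 bond is orthogonal to the radical p orbital), and reductive elimination from trivalent nickel should outrun β-hydride elimination toward the benzofuran.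

Step 20
Reactants: 30 the fully protected trimer from step 19
Product: 31 gnetin K
Conditions: TBAF (12 equiv), THF/MeOH (1:1), 0 °C to rt, under argon; then AcOH
Reagents that add atoms: none
Why: Fluoride removes all seven silyl groups, and the two residual benzyl ethers, now 4-oxidobenzyl aryl ethers, fragment by 1,6-elimination to para-quinone methides that methanol intercepts; no stereocentre is touched, since any reversible opening of a dihydrobenzofuran through its own 4-oxidophenyl group recloses to the favoured trans ring.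

**Compound list**

1 | 5-bromoresorcinol | Oc1cc(O)cc(Br)c1 | starting material
2 | 5-bromo-2-iodobenzene-1,3-diol | Oc1cc(Br)cc(O)c1I | intermediate
3 | vanillin | COc1cc(C=O)ccc1O | starting material
4 | 4-(TBSO)-3-methoxybenzaldehyde | COc1cc(C=O)ccc1O[Si](C)(C)C(C)(C)C | intermediate
5 | [4-(TBSO)-3-methoxyphenyl]methanol | COc1cc(CO)ccc1O[Si](C)(C)C(C)(C)C | intermediate
6 | 5-bromo-2-iodo-1,3-bis{[4-(TBSO)-3-methoxybenzyl]oxy}benzene | Ic1c(OCc2ccc(O[Si](C)(C)C(C)(C)C)c(OC)c2)cc(Br)cc1OCc1ccc(O[Si](C)(C)C(C)(C)C)c(OC)c1 | intermediate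
7 | (4-bromo-2,6-bis{[4-(TBSO)-3-methoxybenzyl]oxy}phenyl)magnesium chloride | Cl[Mg]c1c(OCc2ccc(O[Si](C)(C)C(C)(C)C)c(OC)c2)cc(Br)cc1OCc1ccc(O[Si](C)(C)C(C)(C)C)c(OC)c1 | intermediate
8 | methyl 2-(4-bromo-2,6-bis{[4-(TBSO)-3-methoxybenzyl]oxy}phenyl)-2-oxoacetate | COC(=O)C(=O)c1c(OCc2ccc(O[Si](C)(C)C(C)(C)C)c(OC)c2)cc(Br)cc1OCc1ccc(O[Si](C)(C)C(C)(C)C)c(OC)c1 | intermediate
9 | N-tosylhydrazone of 8 | COC(=O)C(=NNS(=O)(=O)c1ccc(C)cc1)c1c(OCc2ccc(O[Si](C)(C)C(C)(C)C)c(OC)c2)cc(Br)cc1OCc1ccc(O[Si](C)(C)C(C)(C)C)c(OC)c1 | intermediate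
10 | methyl 2-(4-bromo-2,6-bis{[4-(TBSO)-3-methoxybenzyl]oxy}phenyl)-2-diazoacetate | COC(=O)C(=[N+]=[N-])c1c(OCc2ccc(O[Si](C)(C)C(C)(C)C)c(OC)c2)cc(Br)cc1OCc1ccc(O[Si](C)(C)C(C)(C)C)c(OC)c1 | intermediate
11 | methyl (2S,3R)-6-bromo-2-[4-(TBSO)-3-methoxyphenyl]-4-{[4-(TBSO)-3-methoxybenzyl]oxy}-2,3-dihydrobenzofuran-3-carboxylate | COC(=O)[C@H]1[C@@H](c2ccc(O[Si](C)(C)C(C)(C)C)c(OC)c2)Oc2cc(Br)cc(OCc3ccc(O[Si](C)(C)C(C)(C)C)c(OC)c3)c21 | intermediate
12 | (2S,3R)-6-bromo-2-[4-(TBSO)-3-methoxyphenyl]-4-{[4-(TBSO)-3-methoxybenzyl]oxy}-2,3-dihydrobenzofuran-3-carboxylic acid | OC(=O)[C@H]1[C@@H](c2ccc(O[Si](C)(C)C(C)(C)C)c(OC)c2)Oc2cc(Br)cc(OCc3ccc(O[Si](C)(C)C(C)(C)C)c(OC)c3)c21 | intermediate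
13 | 1,3-dioxoisoindolin-2-yl ester of 12 | O=C1c2ccccc2C(=O)N1OC(=O)[C@H]1[C@@H](c2ccc(O[Si](C)(C)C(C)(C)C)c(OC)c2)Oc2cc(Br)cc(OCc3ccc(O[Si](C)(C)C(C)(C)C)c(OC)c3)c21 | intermediate
14 | 1-bromo-3,5-bis(TBSO)benzene | CC(C)(C)[Si](C)(C)Oc1cc(Br)cc(O[Si](C)(C)C(C)(C)C)c1 | intermediate
15 | bis[3,5-bis(TBSO)phenyl]zinc | CC(C)(C)[Si](C)(C)Oc1cc(O[Si](C)(C)C(C)(C)C)cc([Zn]c2cc(O[Si](C)(C)C(C)(C)C)cc(O[Si](C)(C)C(C)(C)C)c2)c1 | intermediate
16 | (2S,3S)-6-bromo-3-[3,5-bis(TBSO)phenyl]-2-[4-(TBSO)-3-methoxyphenyl]-4-{[4-(TBSO)-3-methoxybenzyl]oxy}-2,3-dihydrobenzofuran | CC(C)(C)[Si](C)(C)Oc1cc(O[Si](C)(C)C(C)(C)C)cc(c1)[C@@H]1[C@@H](c2ccc(O[Si](C)(C)C(C)(C)C)c(OC)c2)Oc2cc(Br)cc(OCc3ccc(O[Si](C)(C)C(C)(C)C)c(OC)c3)c21 | intermediate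
17 | 4-hydroxybenzaldehyde | O=Cc1ccc(O)cc1 | starting material
18 | 4-(TBSO)benzaldehyde | O=Cc1ccc(O[Si](C)(C)C(C)(C)C)cc1 | intermediate
19 | [4-(TBSO)phenyl]methanol | OCc1ccc(O[Si](C)(C)C(C)(C)C)cc1 | intermediate
20 | 5-bromo-2-iodo-1,3-bis{[4-(TBSO)benzyl]oxy}benzene | Ic1c(OCc2ccc(O[Si](C)(C)C(C)(C)C)cc2)cc(Br)cc1OCc1ccc(O[Si](C)(C)C(C)(C)C)cc1 | intermediate
21 | (4-bromo-2,6-bis{[4-(TBSO)benzyl]oxy}phenyl)magnesium chloride | Cl[Mg]c1c(OCc2ccc(O[Si](C)(C)C(C)(C)C)cc2)cc(Br)cc1OCc1ccc(O[Si](C)(C)C(C)(C)C)cc1 | intermediate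
22 | methyl 2-(4-bromo-2,6-bis{[4-(TBSO)benzyl]oxy}phenyl)-2-oxoacetate | COC(=O)C(=O)c1c(OCc2ccc(O[Si](C)(C)C(C)(C)C)cc2)cc(Br)cc1OCc1ccc(O[Si](C)(C)C(C)(C)C)cc1 | intermediate
23 | N-tosylhydrazone of 22 | COC(=O)C(=NNS(=O)(=O)c1ccc(C)cc1)c1c(OCc2ccc(O[Si](C)(C)C(C)(C)C)cc2)cc(Br)cc1OCc1ccc(O[Si](C)(C)C(C)(C)C)cc1 | intermediate
24 | methyl 2-(4-bromo-2,6-bis{[4-(TBSO)benzyl]oxy}phenyl)-2-diazoacetate | COC(=O)C(=[N+]=[N-])c1c(OCc2ccc(O[Si](C)(C)C(C)(C)C)cc2)cc(Br)cc1OCc1ccc(O[Si](C)(C)C(C)(C)C)cc1 | intermediate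
25 | methyl (2R,3S)-6-bromo-2-[4-(TBSO)phenyl]-4-{[4-(TBSO)benzyl]oxy}-2,3-dihydrobenzofuran-3-carboxylate | COC(=O)[C@@H]1[C@H](c2ccc(O[Si](C)(C)C(C)(C)C)cc2)Oc2cc(Br)cc(OCc3ccc(O[Si](C)(C)C(C)(C)C)cc3)c21 | intermediate
26 | tert-butyldimethyl(4-vinylphenoxy)silane | C=Cc1ccc(O[Si](C)(C)C(C)(C)C)cc1 | starting material
27 | methyl (2R,3S)-2-[4-(TBSO)phenyl]-4-{[4-(TBSO)benzyl]oxy}-6-[(E)-4-(TBSO)styryl]-2,3-dihydrobenzofuran-3-carboxylate | COC(=O)[C@@H]1[C@H](c2ccc(O[Si](C)(C)C(C)(C)C)cc2)Oc2cc(/C=C/c3ccc(O[Si](C)(C)C(C)(C)C)cc3)cc(OCc3ccc(O[Si](C)(C)C(C)(C)C)cc3)c21 | intermediate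
28 | (2R,3S)-2-[4-(TBSO)phenyl]-4-{[4-(TBSO)benzyl]oxy}-6-[(E)-4-(TBSO)styryl]-2,3-dihydrobenzofuran-3-carboxylic acid | OC(=O)[C@@H]1[C@H](c2ccc(O[Si](C)(C)C(C)(C)C)cc2)Oc2cc(/C=C/c3ccc(O[Si](C)(C)C(C)(C)C)cc3)cc(OCc3ccc(O[Si](C)(C)C(C)(C)C)cc3)c21 | intermediate
29 | 1,3-dioxoisoindolin-2-yl ester of 28 | O=C1c2ccccc2C(=O)N1OC(=O)[C@@H]1[C@H](c2ccc(O[Si](C)(C)C(C)(C)C)cc2)Oc2cc(/C=C/c3ccc(O[Si](C)(C)C(C)(C)C)cc3)cc(OCc3ccc(O[Si](C)(C)C(C)(C)C)cc3)c21 | intermediate
30 | protected gnetin K: (2S,3S)-3-[3,5-bis(TBSO)phenyl]-2-[4-(TBSO)-3-methoxyphenyl]-4-{[4-(TBSO)-3-methoxybenzyl]oxy}-6-{(2R,3R)-2-[4-(TBSO)phenyl]-4-{[4-(TBSO)benzyl]oxy}-6-[(E)-4-(TBSO)styryl]-2,3-dihydrobenzofuran-3-yl}-2,3-dihydrobenzofuran | COc1cc([C@H]2Oc3cc([C@@H]4c5c(OCc7ccc(O[Si](C)(C)C(C)(C)C)cc7)cc(/C=C/c6ccc(O[Si](C)(C)C(C)(C)C)cc6)cc5O[C@H]4c4ccc(O[Si](C)(C)C(C)(C)C)cc4)cc(OCc4ccc(O[Si](C)(C)C(C)(C)C)c(OC)c4)c3[C@@H]2c2cc(O[Si](C)(C)C(C)(C)C)cc(O[Si](C)(C)C(C)(C)C)c2)ccc1O[Si](C)(C)C(C)(C)C | intermediate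
31 | gnetin K | COc1cc([C@H]2Oc3cc([C@@H]4c5c(O)cc(/C=C/c6ccc(O)cc6)cc5O[C@H]4c4ccc(O)cc4)cc(O)c3[C@@H]2c2cc(O)cc(O)c2)ccc1O | target

**Totals and risks**

Total step count: 20. Longest linear sequence: 10 steps (steps 1, 12–20; equally steps 1, 3–8, 10, 19, 20).

Steps most likely to fail:

1. Step 19. The C3–nickel intermediate may lose a β-hydride (aromatisation to the benzofuran), or the two electrophiles may be activated at mismatched rates (radical dimerisation, hydrodebromination of the aryl bromide). The fallback moves the union to a metal-free 1,2-metallate manifold; it sets out from 29 and 16 and returns to the route at 30. Photochemical decarboxylative borylation of 29 (bis(catecholato)diboron, DMAc, 450 nm light, which the stilbene does not absorb) would capture the same C3 radical trans to the C2 aryl group and give catechol boronate F1. This is transesterified in the flask with pinacol and Et3N to pinacol boronate F2 (3R, boron trans to the C2 aryl group). Bromide 16 is converted with n-BuLi (THF, −78 °C) into aryllithium F3, which adds to F2 to give lithium boronate complex F4. NBS (THF/MeOH, −78 °C) then brominates the aryl ring of F4 ortho to boron (C5 or C7 of ring system A, each ortho or para to a ring oxygen), triggering stereoretentive 1,2-migration of C3 from boron to carbon and loss of boron and bromide, which gives 30.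

2. Step 10. The aryl carbon–bromine bond of the substrate may be consumed by the low-valent iron–aryl species, or capture of the hindered C3 radical may be slow (reduction to C3–H). The fallback uses the same metal-free sequence, which leaves the aryl bromide untouched; it sets out from 13 and 14 and returns at 16. Photochemical decarboxylative borylation of 13 gives catechol boronate F5, exchanged in the flask to pinacol boronate F6 (3S, boron trans to the C2 aryl group). Bromide 14 and n-BuLi give aryllithium F7, which adds to F6 to form lithium boronate complex F8. NBS at −78 °C then brominates the 3,5-bis(silyloxy)phenyl ring ortho or para to boron and induces the stereoretentive 1,2-shift and elimination to 16.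

3. Step 15. Both ortho positions of the carbene-bearing ring are substituted, which twists the aryl group out of conjugation with the carbene and may erode enantiofacial discrimination. The fallback replaces catalyst control by separation; it sets out from 24 and returns at 25. Insertion with the achiral catalyst Rh2(esp)2 (CH2Cl2, 0 °C) would give 25 together with its enantiomer F9, and the two are separated at this small, early stage by preparative chromatography on a chiral stationary phase.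

Further compounds
F1 | step 19 | 2-{(2R,3R)-2-[4-(TBSO)phenyl]-4-{[4-(TBSO)benzyl]oxy}-6-[(E)-4-(TBSO)styryl]-2,3-dihydrobenzofuran-3-yl}-1,3,2-benzodioxaborole | O1c2ccccc2OB1[C@H]1[C@H](c2ccc(O[Si](C)(C)C(C)(C)C)cc2)Oc2cc(/C=C/c3ccc(O[Si](C)(C)C(C)(C)C)cc3)cc(OCc3ccc(O[Si](C)(C)C(C)(C)C)cc3)c21
F2 | step 19 | 2-{(2R,3R)-2-[4-(TBSO)phenyl]-4-{[4-(TBSO)benzyl]oxy}-6-[(E)-4-(TBSO)styryl]-2,3-dihydrobenzofuran-3-yl}-4,4,5,5-tetramethyl-1,3,2-dioxaborolane | CC1(C)OB(OC1(C)C)[C@H]1[C@H](c2ccc(O[Si](C)(C)C(C)(C)C)cc2)Oc2cc(/C=C/c3ccc(O[Si](C)(C)C(C)(C)C)cc3)cc(OCc3ccc(O[Si](C)(C)C(C)(C)C)cc3)c21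
F3 | step 19 | {(2S,3S)-3-[3,5-bis(TBSO)phenyl]-2-[4-(TBSO)-3-methoxyphenyl]-4-{[4-(TBSO)-3-methoxybenzyl]oxy}-2,3-dihydrobenzofuran-6-yl}lithium | CC(C)(C)[Si](C)(C)Oc1cc(O[Si](C)(C)C(C)(C)C)cc(c1)[C@@H]1[C@@H](c2ccc(O[Si](C)(C)C(C)(C)C)c(OC)c2)Oc2cc([Li])cc(OCc3ccc(O[Si](C)(C)C(C)(C)C)c(OC)c3)c21
F4 | step 19 | lithium boronate complex formed from F2 and F3 (boron bound to C3 of ring system B, C6 of ring system A and pinacolate) | [Li+].CC(C)(C)[Si](C)(C)Oc1cc(O[Si](C)(C)C(C)(C)C)cc(c1)[C@@H]1[C@@H](c2ccc(O[Si](C)(C)C(C)(C)C)c(OC)c2)Oc2cc([B-]3(OC(C)(C)C(C)(C)O3)[C@H]3[C@H](c4ccc(O[Si](C)(C)C(C)(C)C)cc4)Oc4cc(/C=C/c5ccc(O[Si](C)(C)C(C)(C)C)cc5)cc(OCc5ccc(O[Si](C)(C)C(C)(C)C)cc5)c43)cc(OCc3ccc(O[Si](C)(C)C(C)(C)C)c(OC)c3)c21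
F5 | step 10 | 2-{(2S,3S)-6-bromo-2-[4-(TBSO)-3-methoxyphenyl]-4-{[4-(TBSO)-3-methoxybenzyl]oxy}-2,3-dihydrobenzofuran-3-yl}-1,3,2-benzodioxaborole | O1c2ccccc2OB1[C@@H]1[C@@H](c2ccc(O[Si](C)(C)C(C)(C)C)c(OC)c2)Oc2cc(Br)cc(OCc3ccc(O[Si](C)(C)C(C)(C)C)c(OC)c3)c21
F6 | step 10 | 2-{(2S,3S)-6-bromo-2-[4-(TBSO)-3-methoxyphenyl]-4-{[4-(TBSO)-3-methoxybenzyl]oxy}-2,3-dihydrobenzofuran-3-yl}-4,4,5,5-tetramethyl-1,3,2-dioxaborolane | CC1(C)OB(OC1(C)C)[C@@H]1[C@@H](c2ccc(O[Si](C)(C)C(C)(C)C)c(OC)c2)Oc2cc(Br)cc(OCc3ccc(O[Si](C)(C)C(C)(C)C)c(OC)c3)c21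
F7 | step 10 | [3,5-bis(TBSO)phenyl]lithium | CC(C)(C)[Si](C)(C)Oc1cc([Li])cc(O[Si](C)(C)C(C)(C)C)c1
F8 | step 10 | lithium boronate complex formed from F6 and F7 | [Li+].CC1(C)O[B-](OC1(C)C)(c1cc(O[Si](C)(C)C(C)(C)C)cc(O[Si](C)(C)C(C)(C)C)c1)[C@@H]1[C@@H](c2ccc(O[Si](C)(C)C(C)(C)C)c(OC)c2)Oc2cc(Br)cc(OCc3ccc(O[Si](C)(C)C(C)(C)C)c(OC)c3)c21
F9 | step 15 | methyl (2S,3R)-6-bromo-2-[4-(TBSO)phenyl]-4-{[4-(TBSO)benzyl]oxy}-2,3-dihydrobenzofuran-3-carboxylate (enantiomer of 25) | COC(=O)[C@H]1[C@@H](c2ccc(O[Si](C)(C)C(C)(C)C)cc2)Oc2cc(Br)cc(OCc3ccc(O[Si](C)(C)C(C)(C)C)cc3)c21
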